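**Retrosynthetic overview**
1. Target ⇐ hydroperoxide unmasked last from a peroxyketal; (E,E)-diene ⇐ Stille coupling of an (E)-vinyl iodide core (28) with a peroxyketal-bearing (E)-vinylstannane (32).
2. Ring B (cis-4-methyl-5-alkylcyclopent-2-enone) ⇐ ring-closing metathesis of a vinyl ketone; C1′/C5′ ⇐ Ireland–Claisen rearrangement of an (E)-crotyl ester (anti acid = cis enone).
3. Ring A (C1, C3, C5 at once) ⇐ ozonolytic unveiling of a bridgehead-silyloxy norbornene ⇐ catalytic asymmetric Diels–Alder of 1,3-bis(silyloxy)cyclopentadiene with an acrylimide (key step).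
4. Ring order: ring A first (cyclopentadiene → norbornene → cyclopentane), ring B last by metathesis; side chain by alkyne carboalumination/iodination, then Stille.

Assumption: locants used throughout are ring A = cyclopentane (C1 carbinol carbon, C3 side-chain carbon, C5 carbon bearing ring B) and ring B = cyclopentenone (C1′ on C5, C2′ = C=O, C5′ bears CH3); the target is (1R,3S,5S,1′S,5′R) with a cis-disubstituted enone; (R,R)-tBu-box = 2,2′-(propane-2,2-diyl)bis[(4R)-4-tert-butyl-4,5-dihydro-1,3-oxazole].

**Step 1**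
Reactants: 1 cyclopentane-1,3-dione
Product: 2 1,3-bis(triethylsilyloxy)cyclopenta-1,3-diene
Conditions: Et3SiOTf (2.2 equiv), Et3N (3 equiv), CH2Cl2, 0 °C; used at once
Reagents that add atoms: triethylsilyl trifluoromethanesulfonate, CC[Si](CC)(CC)OS(=O)(=O)C(F)(F)F
Why: Soft double enolisation of a 1,3-diketone with a silyl triflate gives the bis(silyl dienol ether), and the 1,5-hydrogen shift of this diene is degenerate, so a single diene isomer is present.

**Step 2**
Reactants: 2 bis(silyloxy)diene; 3 3-acryloyl-1,3-oxazolidin-2-one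
Product: 4 endo bridgehead-silyloxy norbornene imide
Conditions: [Cu((R,R)-tBu-box)](SbF6)2 (10 mol%), CH2Cl2, −78 °C; used crude
Reagents that add atoms: none
Why: Proposed new method: endo [4+2] cycloaddition of the electron-rich diene 2 to the acrylimide held s-cis by two-point binding on the square-planar divalent copper complex, the diene adding to the Cα-Si face left open by the tert-butyl groups and the acyl-bearing carbon bonding to the silyloxy terminus (ortho rule), which sets C1, C3 and C5 in one step (a stepwise Michael/Michael path leads to the same adduct); the closest known reactions are bis(oxazoline)–copper-catalysed Diels–Alder reactions of this imide with cyclopentadiene and 1-oxygenated butadienes, and Diels–Alder reactions of 1-alkoxy-3-silyloxycyclohexa-1,3-dienes that give bridgehead-oxygenated bicycles.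

**Step 3**
Reactants: 4 endo bridgehead-silyloxy norbornene imide
Product: 7 silyloxy γ-lactone acid, via methoxy hydroperoxide 5 (not isolated), via hydroxymethyl imide 6 (not isolated)
Conditions: O3, CH2Cl2/MeOH 3:1, −78 °C; then NaBH4, −78 → 0 °C; aq. citric acid work-up
Reagents that add atoms: ozone, O=[O+][O-]
Why: Criegee ozonolysis cleaves only the silyl enol ether (carbonyl oxide trapped by methanol), unveiling ring A as an aldehyde/acid pair with no stereocentre touched; borohydride reduces the aldehyde and the alkoxide, cis to the imide, lactonises and expels the oxazolidinone.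

**Step 4**
Reactants: 7 silyloxy γ-lactone acid
Product: 8 lactone alcohol
Conditions: BH3·SMe2 (2 equiv), THF, 0 → 23 °C; MeOH quench
Reagents that add atoms: none
Why: Borane reduces a carboxylic acid much faster than a lactone (chemoselective borane reduction), giving the C3 hydroxymethyl group.

**Step 5**
Reactants: 8 lactone alcohol
Product: 9 lactone aldehyde
Conditions: TEMPO (10 mol%), PhI(OAc)2 (1.2 equiv), CH2Cl2, 23 °C
Reagents that add atoms: none
Why: Oxoammonium (TEMPO) oxidation stops at the aldehyde under neutral conditions, so the C3 centre alpha to the new aldehyde is not epimerised.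

**Step 6**
Reactants: 9 lactone aldehyde
Product: 10 lactone alkyne
Conditions: dimethyl (1-diazo-2-oxopropyl)phosphonate, K2CO3, MeOH, 0 °C
Reagents that add atoms: dimethyl (1-diazo-2-oxopropyl)phosphonate, CC(=O)C(=[N+]=[N-])P(=O)(OC)OC
Why: Seyferth–Gilbert homologation with the Ohira–Bestmann reagent converts the aldehyde into the terminal alkyne at 0 °C, faster than alpha-epimerisation or lactone methanolysis.

**Step 7**
Reactants: 10 lactone alkyne
Product: 12 vinyl iodide lactone, via alkenyl(dimethyl)alane 11 (not isolated)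
Conditions: AlMe3 (2.5 equiv), Cp2ZrCl2 (0.3 equiv), CH2Cl2, −20 → 0 °C; then I2, THF, −30 °C
Reagents that add atoms: trimethylaluminium, C[Al](C)C; iodine, II
Why: Negishi zirconium-catalysed carboalumination adds methyl and aluminium syn (methyl to the internal carbon) and iodinolysis proceeds with retention, giving the (E)-trisubstituted vinyl iodide; the low temperature spares the lactone.

**Step 8**
Reactants: 12 vinyl iodide lactone
Product: 15 silyl ether acid, via lithium hydroxy-carboxylate 13 (not isolated), via silyl ether silyl ester 14 (not isolated)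
Conditions: LiOH, THF/H2O, 23 °C, concentrate; TBSCl, imidazole, DMF; then K2CO3 (cat.), MeOH/H2O, pH 5 work-up
Reagents that add atoms: lithium hydroxide, [Li+].[OH-]; tert-butyldimethylsilyl chloride, CC(C)(C)[Si](C)(C)Cl
Why: Saponification opens the lactone, and persilylation followed by selective hydrolysis of the labile silyl ester leaves the primary alcohol capped so the hydroxy acid cannot relactonise (protecting-group adjustment, no stereocentre affected).

**Step 9**
Reactants: 15 silyl ether acid
Product: 17 diazoketone, via mixed carbonic anhydride 16 (not isolated)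
Conditions: iBuOCOCl, Et3N, THF, −15 °C; then Me3SiCHN2, MeCN, 0 → 23 °C
Reagents that add atoms: trimethylsilyldiazomethane, C[Si](C)(C)C=[N+]=[N-]
Why: First half of an Arndt–Eistert homologation: the activated acid acylates the diazo carbon and the silyl group is lost on work-up, leaving C5 untouched.

**Step 10**
Reactants: 17 diazoketone; 18 (E)-but-2-en-1-ol
Product: 20 crotyl ester, via ketene 19 (not isolated)
Conditions: AgO2CPh (10 mol%), Et3N, 18 (5 equiv), THF, −25 → 23 °C, dark
Reagents that add atoms: none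
Why: Silver-catalysed Wolff rearrangement moves C5 with retention to give the ketene, which crotyl alcohol traps directly as the homologated Ireland–Claisen substrate.

**Step 11**
Reactants: 20 crotyl ester
Product: 23 anti pentenoic acid, via silyl ketene acetal 21 (not isolated), via trimethylsilyl ester 22 (not isolated)
Conditions: LiN(iPr)2 (1.3 equiv), THF, −78 °C; Me3SiCl/Et3N; −78 → 40 °C; aq. citric acid
Reagents that add atoms: none
Why: Ireland–Claisen rearrangement: kinetic enolisation in THF gives the (E)-silyl ketene acetal, which with the (E)-crotyl group passes through a chair transition state to the anti acid (the future cis enone), and 1,3-allylic strain turns H-5 into the acetal plane so the allyl unit adds anti to the quaternary C1, setting C1′ as S and C5′ as R.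

**Step 12**
Reactants: 23 anti pentenoic acid
Product: 24 Weinreb amide
Conditions: MeNH(OMe)·HCl, EDC·HCl, HOBt (cat.), N-methylmorpholine, CH2Cl2, 0 → 23 °C
Reagents that add atoms: N,O-dimethylhydroxylamine hydrochloride, CNOC.Cl
Why: Carbodiimide amide coupling of a non-N-acylated acid proceeds without loss of the alpha centre and gives the acylating group needed for clean mono-addition.

**Step 13**
Reactants: 24 Weinreb amide
Product: 25 vinyl ketone
Conditions: CH2=CHMgBr (3 equiv), THF, −20 → 0 °C; inverse quench into cold 1 M HCl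
Reagents that add atoms: vinylmagnesium bromide, C=C[Mg]Br
Why: Weinreb ketone synthesis: the magnesium chelate stops at mono-addition, and the acidic inverse quench prevents conjugate addition of the released amine and enolisation at C1′.

**Step 14**
Reactants: 25 vinyl ketone
Product: 26 silylated cyclopentenone
Conditions: second-generation Grubbs catalyst RuCl2(H2IMes)(PCy3)(=CHPh) (5 mol%), CH2Cl2 (5 mM), 40 °C
Reagents that add atoms: none
Why: Ring-closing metathesis between the terminal alkene and the enone vinyl group closes ring B under neutral conditions, so the base-labile cis C1′/C5′ relationship from step 11 is kept; the trisubstituted vinyl iodide is inert.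

**Step 15**
Reactants: 26 silylated cyclopentenone
Product: 27 diol
Conditions: HF·pyridine, pyridine, THF, 0 → 23 °C
Reagents that add atoms: none
Why: Buffered fluoride cleaves both the primary TBS and the tertiary triethylsilyl ether without enolising the ketone.

**Step 16**
Reactants: 27 diol
Product: 28 vinyl iodide acetate
Conditions: Ac2O, pyridine, DMAP (cat.), CH2Cl2, 0 °C
Reagents that add atoms: acetic anhydride, CC(=O)OC(C)=O
Why: Acylation is selective for the primary hydroxyl because the tertiary C1 hydroxyl is unreactive under these conditions.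

**Step 17**
Reactants: 29 2-methylbut-3-yn-2-ol
Product: 30 2-hydroperoxy-2-methylbut-3-yne
Conditions: 50% aq. H2O2, H2SO4 (cat.), 0 °C
Reagents that add atoms: hydrogen peroxide, OO
Why: Acid-catalysed perhydrolysis of a tertiary propargylic alcohol (SN1) gives the tertiary hydroperoxide cleanly, since the propargylic cation is captured at the tertiary carbon.

**Step 18**
Reactants: 30 2-hydroperoxy-2-methylbut-3-yne
Product: 31 alkynyl peroxyketal
Conditions: 2-methoxypropene, PPTS (cat.), CH2Cl2, 0 °C
Reagents that add atoms: 2-methoxypropene, COC(C)=C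
Why: Acid-catalysed addition of the hydroperoxide to the enol ether masks it as a di-tertiary peroxyketal that is inert to palladium and is removed by mild aqueous acid.

**Step 19**
Reactants: 31 alkynyl peroxyketal
Product: 32 (E)-vinylstannane peroxyketal
Conditions: Bu3SnH (1.1 equiv, slow addition), PdCl2(PPh3)2 (2 mol%), BHT (cat.), THF, 0 °C, dark
Reagents that add atoms: tributyltin hydride, CCCC[SnH](CCCC)CCCC
Why: Palladium-catalysed hydrostannation is a polar syn addition that places tin on the terminus remote from the quaternary carbon, giving the (E)-stannane, while the hindered di-tertiary peroxide is untouched by zerovalent palladium and reacts only slowly with stannyl radicals, which the inhibitor suppresses.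

**Step 20**
Reactants: 28 vinyl iodide acetate; 32 (E)-vinylstannane peroxyketal
Product: 33 peroxyketal of the target
Conditions: Pd2(dba)3 (5 mol%), AsPh3 (20 mol%), NMP, 23 °C, dark
Reagents that add atoms: none
Why: Stille coupling under neutral, room-temperature conditions joins the two alkenyl partners with retention of both geometries to give the (E,E)-diene without disturbing the peroxide, the acetate or the epimerisable cis enone.

**Step 21**
Reactants: 33 peroxyketal of the target
Product: 34 CNP0204569.2
Conditions: AcOH/THF/H2O 4:2:1, 23 °C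
Reagents that add atoms: none
Why: Mild acid hydrolysis of the peroxyketal releases the tertiary hydroperoxide and leaves the acetate, the tertiary alcohol and the cis enone intact.

**Compound list**
1 | cyclopentane-1,3-dione | O=C1CCC(=O)C1 | starting material
2 | 1,3-bis(triethylsilyloxy)cyclopenta-1,3-diene | CC[Si](CC)(CC)OC1=CC(O[Si](CC)(CC)CC)=CC1 | intermediate
3 | 3-acryloyl-1,3-oxazolidin-2-one | C=CC(=O)N1CCOC1=O | starting material
4 | 3-{[1,5-bis(triethylsilyloxy)bicyclo[2.2.1]hept-5-en-2-yl]carbonyl}-1,3-oxazolidin-2-one, acyl group endo on C2 next to the silyloxy bridgehead (bridgeheads = future C1 and C3, C2 = future C5) | CC[Si](CC)(CC)OC1=C[C@@]2(O[Si](CC)(CC)CC)C[C@@H]1C[C@H]2C(=O)N1CCOC1=O | intermediate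
5 | ring A with C1(OSiEt3)[CH(OMe)OOH], C3–CO2SiEt3, C5–C(=O)-oxazolidinone; three carbon substituents cis, OSiEt3 trans; peracetal carbon unassigned | COC(OO)[C@@]1(O[Si](CC)(CC)CC)C[C@@H](C(=O)O[Si](CC)(CC)CC)C[C@H]1C(=O)N1CCOC1=O | intermediate
6 | ring A with C1(OSiEt3)(CH2OH), C3–CO2H, C5–C(=O)-oxazolidinone, all-cis carbon substituents | OC[C@@]1(O[Si](CC)(CC)CC)C[C@@H](C(=O)O)C[C@H]1C(=O)N1CCOC1=O | intermediate
7 | cis-fused γ-lactone acid: lactone C=O on C5, lactone O–CH2 on C1, C1–OSiEt3 trans to the lactone bridge, C3–CO2H cis to it | O=C1OC[C@@]2(O[Si](CC)(CC)CC)C[C@@H](C(=O)O)C[C@H]21 | intermediate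
8 | as 7 with C3–CH2OH | O=C1OC[C@@]2(O[Si](CC)(CC)CC)C[C@@H](CO)C[C@H]21 | intermediate
9 | as 7 with C3–CHO | O=C1OC[C@@]2(O[Si](CC)(CC)CC)C[C@@H](C=O)C[C@H]21 | intermediate
10 | as 7 with C3–C≡CH | O=C1OC[C@@]2(O[Si](CC)(CC)CC)C[C@@H](C#C)C[C@H]21 | intermediate
11 | as 7 with C3–(E)-C(CH3)=CH–AlMe2 | O=C1OC[C@@]2(O[Si](CC)(CC)CC)C[C@@H](/C(C)=C/[Al](C)C)C[C@H]21 | intermediate
12 | as 7 with C3–(E)-C(CH3)=CHI | O=C1OC[C@@]2(O[Si](CC)(CC)CC)C[C@@H](/C(C)=C/I)C[C@H]21 | intermediate
13 | lithium carboxylate: C1(OSiEt3)(CH2OH), C3 (E)-1-iodoprop-1-en-2-yl, C5–CO2Li, all-cis carbon substituents | OC[C@@]1(O[Si](CC)(CC)CC)C[C@@H](/C(C)=C/I)C[C@H]1C(=O)[O-].[Li+] | intermediate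
14 | as 13 with C1–CH2OTBS and C5–CO2TBS | CC(C)(C)[Si](C)(C)OC[C@@]1(O[Si](CC)(CC)CC)C[C@@H](/C(C)=C/I)C[C@H]1C(=O)O[Si](C)(C)C(C)(C)C | intermediate
15 | acid: C1(OSiEt3)(CH2OTBS), C3 (E)-iodopropenyl, C5–CO2H | CC(C)(C)[Si](C)(C)OC[C@@]1(O[Si](CC)(CC)CC)C[C@@H](/C(C)=C/I)C[C@H]1C(=O)O | intermediate
16 | isobutyl carbonic mixed anhydride of 15 | CC(C)(C)[Si](C)(C)OC[C@@]1(O[Si](CC)(CC)CC)C[C@@H](/C(C)=C/I)C[C@H]1C(=O)OC(=O)OCC(C)C | intermediate
17 | diazomethyl ketone, C5–C(=O)CHN2 | CC(C)(C)[Si](C)(C)OC[C@@]1(O[Si](CC)(CC)CC)C[C@@H](/C(C)=C/I)C[C@H]1C(=O)C=[N+]=[N-] | intermediate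
18 | (E)-but-2-en-1-ol | C/C=C/CO | starting material
19 | ketene, C5–CH=C=O | CC(C)(C)[Si](C)(C)OC[C@@]1(O[Si](CC)(CC)CC)C[C@@H](/C(C)=C/I)C[C@H]1C=C=O | intermediate
20 | (E)-but-2-enyl ester, C5–CH2–CO2CH2CH=CHCH3 | CC(C)(C)[Si](C)(C)OC[C@@]1(O[Si](CC)(CC)CC)C[C@@H](/C(C)=C/I)C[C@H]1CC(=O)OC/C=C/C | intermediate
21 | (E)-O-trimethylsilyl ketene acetal of 20 (C5 cis to the crotyloxy group) | CC(C)(C)[Si](C)(C)OC[C@@]1(O[Si](CC)(CC)CC)C[C@@H](/C(C)=C/I)C[C@H]1/C=C(/O[Si](C)(C)C)OC/C=C/C | intermediate
22 | trimethylsilyl ester of 23 | CC(C)(C)[Si](C)(C)OC[C@@]1(O[Si](CC)(CC)CC)C[C@@H](/C(C)=C/I)C[C@H]1[C@H]([C@H](C)C=C)C(=O)O[Si](C)(C)C | intermediate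
23 | (2S,3R)-3-methylpent-4-enoic acid carrying ring A (through C5) at C2; anti; C2 = C1′, C3 = C5′ | CC(C)(C)[Si](C)(C)OC[C@@]1(O[Si](CC)(CC)CC)C[C@@H](/C(C)=C/I)C[C@H]1[C@H]([C@H](C)C=C)C(=O)O | intermediate
24 | N-methoxy-N-methylamide of 23 | CC(C)(C)[Si](C)(C)OC[C@@]1(O[Si](CC)(CC)CC)C[C@@H](/C(C)=C/I)C[C@H]1[C@H]([C@H](C)C=C)C(=O)N(C)OC | intermediate
25 | (4S,5R)-5-methyl-4-(ring A)hepta-1,6-dien-3-one | CC(C)(C)[Si](C)(C)OC[C@@]1(O[Si](CC)(CC)CC)C[C@@H](/C(C)=C/I)C[C@H]1[C@H]([C@H](C)C=C)C(=O)C=C | intermediate
26 | (4R,5S)-4-methyl-5-(ring A)cyclopent-2-en-1-one (cis), ring A = C1(OSiEt3)(CH2OTBS), C3 (E)-iodopropenyl | CC(C)(C)[Si](C)(C)OC[C@@]1(O[Si](CC)(CC)CC)C[C@@H](/C(C)=C/I)C[C@H]1[C@H]1C(=O)C=C[C@H]1C | intermediate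
27 | as 26 with C1(OH)(CH2OH) | OC[C@@]1(O)C[C@@H](/C(C)=C/I)C[C@H]1[C@H]1C(=O)C=C[C@H]1C | intermediate
28 | as 26 with C1(OH)(CH2OAc) | CC(=O)OC[C@@]1(O)C[C@@H](/C(C)=C/I)C[C@H]1[C@H]1C(=O)C=C[C@H]1C | intermediate
29 | 2-methylbut-3-yn-2-ol | C#CC(C)(C)O | starting material
30 | 2-hydroperoxy-2-methylbut-3-yne | C#CC(C)(C)OO | intermediate
31 | 3-[(2-methoxypropan-2-yl)peroxy]-3-methylbut-1-yne | C#CC(C)(C)OOC(C)(C)OC | intermediate
32 | (E)-tributyl{3-[(2-methoxypropan-2-yl)peroxy]-3-methylbut-1-en-1-yl}stannane | CCCC[Sn](CCCC)(CCCC)/C=C/C(C)(C)OOC(C)(C)OC | intermediate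
33 | 2-methoxypropan-2-yl peroxyketal of the target | CC(=O)OC[C@@]1(O)C[C@@H](/C(C)=C/C=C/C(C)(C)OOC(C)(C)OC)C[C@H]1[C@H]1C(=O)C=C[C@H]1C | intermediate
34 | CNP0204569.2, [(1R,2S,4S)-1-hydroxy-4-[(2E,4E)-6-hydroperoxy-6-methylhepta-2,4-dien-2-yl]-2-[(1S,5R)-5-methyl-2-oxocyclopent-3-en-1-yl]cyclopentyl]methyl acetate | CC(=O)OC[C@@]1(O)C[C@@H](/C(C)=C/C=C/C(C)(C)OO)C[C@H]1[C@H]1C(=O)C=C[C@H]1C | target

**Step count and risk**
Total steps: 21 (18 on the main line, 3 for stannane 32). Longest linear sequence: 18 steps (1–16, 20, 21).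

Most likely to fail:

Step 2 (catalytic asymmetric Diels–Alder). The Lewis acid could stop at the Michael stage or open the adduct, and the enantioselectivity is untested for this diene. Fallback: replace catalyst control with a covalently bound auxiliary. Setting out from 2, the diene is combined with commercial (S)-3-acryloyl-4-benzyl-1,3-oxazolidin-2-one and Me2AlCl (1.4 equiv, CH2Cl2, −78 °C). The aluminium chelate holds the imide s-cis and the benzyl group covers the Cα-Re face, so the endo adduct of the same absolute sense forms as the benzyl-oxazolidinone adduct F1. Its stereochemical purity can be raised by chromatography or crystallisation because the isomers are diastereomers. F1 is put through the ozonolysis/NaBH4 conditions of step 3, where lactonisation expels the auxiliary, and the route is rejoined at 7.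

Step 7 (carboalumination next to a lactone). AlMe3 may attack the lactone. Fallback: copper-catalysed methylboration instead of carboalumination. Setting out from 10, CuCl (10 mol%)/Xantphos, bis(pinacolato)diboron, MeI and LiOtBu in THF at 23 °C (syn borylcupration with boron on the terminal carbon, then methylation of the alkenylcopper) give the (E)-alkenyl pinacol boronate F2. Iododeboronation with N-iodosuccinimide in MeCN (retention) returns to the route at 12.

Step 11 (Ireland–Claisen). Enolate geometry or facial selectivity may be lower than the model predicts. Fallback: intermolecular, catalyst-controlled allylation instead of the sigmatropic shift. Setting out from 17, Wolff rearrangement in methanol (AgO2CPh, Et3N) gives the methyl ester F3. LiN(iPr)2/Me3SiCl converts it into its silyl ketene acetal F4. Iridium-catalysed branched-selective allylic alkylation with (E)-crotyl methyl carbonate ([Ir(cod)Cl]2 with a chiral phosphoramidite, ligand enantiomer chosen to give R at C5′; C1′ again set by attack anti to C1) gives the allylated methyl ester F5. Me3SnOH (1,2-dichloroethane, 70 °C) cleaves the ester without epimerisation and the route is rejoined at 23.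

Further compounds
F1 | step 2 | (S)-4-benzyl-3-{[1,5-bis(triethylsilyloxy)bicyclo[2.2.1]hept-5-en-2-yl]carbonyl}-1,3-oxazolidin-2-one, endo, same ring stereochemistry as 4 | CC[Si](CC)(CC)OC1=C[C@@]2(O[Si](CC)(CC)CC)C[C@@H]1C[C@H]2C(=O)N1[C@@H](Cc2ccccc2)COC1=O
F2 | step 7 | lactone of type 7 with C3–(E)-C(CH3)=CH–B(pinacolato) | O=C1OC[C@@]2(O[Si](CC)(CC)CC)C[C@@H](/C(C)=C/B3OC(C)(C)C(C)(C)O3)C[C@H]21
F3 | step 11 | methyl ester, C5–CH2–CO2CH3 (ring A as in 20) | CC(C)(C)[Si](C)(C)OC[C@@]1(O[Si](CC)(CC)CC)C[C@@H](/C(C)=C/I)C[C@H]1CC(=O)OC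
F4 | step 11 | (E)-O-trimethylsilyl ketene acetal of F3 | CC(C)(C)[Si](C)(C)OC[C@@]1(O[Si](CC)(CC)CC)C[C@@H](/C(C)=C/I)C[C@H]1/C=C(/O[Si](C)(C)C)OC
F5 | step 11 | methyl ester of acid 23 | CC(C)(C)[Si](C)(C)OC[C@@]1(O[Si](CC)(CC)CC)C[C@@H](/C(C)=C/I)C[C@H]1[C@H]([C@H](C)C=C)C(=O)OC
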